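(The data come from a simulation for substances that don't exist, noise included.)

No constants were given to me, so I worked from the readings of two earlier runs to foresee the flask below.

| setting | gamma | alpha | flask |
|---|---|---|---|
| E | 5.5 mM | 22 mM | 11 mM |
| remark | run made earlier | run made earlier |  |
| time |  |  | 12 min |

| run | time / min | J / % | G / % |
|---|---|---|---|
| gamma | 0.417 | 2.2 | 70.3 |
| gamma | 1.00 | 1.2 | 66.9 |
| gamma | 2.00 | 0.9 | 58.0 |
| gamma | 3.00 | 0 | 50.6 |
| gamma | 4.00 | 0.1 | 45.7 |
| gamma | 6.00 | 0 | 37.5 |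
| gamma | 8.00 | 0.5 | 32.2 |
| alpha | 1.00 | 1.8 | 64.6 |
| alpha | 2.00 | 1.0 | 56.6 |
| alpha | 3.00 | 0.8 | 47.2 |
| alpha | 4.00 | 1.0 | 40.9 |
| alpha | 5.00 | 0 | 36.3 |
| alpha | 6.00 | 0.5 | 32.6 |
| alpha | 8.00 | 0 | 27.1 |

(scatter of a reading: 0.5 percentage points)

- ratio of J to G at 4.0 s
- ratio of J to G at 12 min
- which of J and G there is more of at 12 min

- E is a solid; its amount is given per volume of the solution
- at the start none of E is in solution

Late J readings stand close to their scatter of 0.5 percentage points, so one reading says little, and I treated J as a small correction to G. From 1.00 min on, the J readings of both runs add up to 7.80% and the G readings to 596%. That gives 0.0131, the pooled ratio ρ, summed J over summed G, good to about 0.00302. I assumed J keeps this ratio to G up to 12 min, and with ρ far below one, G leads. The forecast gave 0.06 at 4.0 s, 0.01 at 12 min, which is lower than my ρ, and G in the lead: “Nothing suggests late growth”.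

The flask gave 0.115 at 4.0 s, 0.0149 at 12 min, and G in the lead.

    2 D → L (k = 2.30 M⁻¹ s⁻¹)
    D ⇌ J (K = 0.0990, k = 0.0280 s⁻¹)
    J ⇌ Z (K = 0.170, k = 0.0270 s⁻¹)
    E ⇌ D, rate k4*(cs4 - [D]) while solid is left; crystals form when [D] > cs4 (solubility = 7.10 mM, k = 0.0830 s⁻¹)
    D ⇌ G (K = 6.50, k = 0.170 s⁻¹)
    D ⇌ Q (K = 17.0, k = 0.0200 s⁻¹)

At 12 min this flask's ratio of J to G stood close to 0.0152, the equilibrium constant of the making of J from D (dissolved E) over that of the loss of D to G, the mark of a pre-equilibrium. On this flask's 24.5% of G, ρ gives 0.321% of J; the flask held 0.365%, less than one reading's scatter, so in a repeat of the run the J readings are worth pooling. With 44 mM of E, G stood at 17.5% at 12.0 min, and ρ gives 0.229% of J. The computed amount there was 0.259%, a ratio of 0.0148.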